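- At the reading of 3.0 min, each flask shows two product signals, target P and isomer of the product Q. The question is the share of P in P + Q, the selectivity.

common to all: substrate 0.20 M

| run | free catalyst | temperature | remark | time |
|---|---|---|---|---|
| ochre | 0.034 mol% | 40 °C | run made earlier |  |
| amber | 0.075 mol% | 82 °C | run made earlier |  |
| Saturday's | 0.05 mol% | 95 °C |  | 3.0 min |
| Tuesday's | 0.05 mol% | 120 °C |  | 3.0 min |
| Friday's | 0.05 mol% | 70 °C |  | 3.0 min |
| Sunday's | 0.05 mol% | 45 °C |  | 3.0 min |

| run | time / min | target / % | isomer of the product / % |
|---|---|---|---|
| ochre | 6.00 | 18.2 | 1.0 |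
| ochre | 15.0 | 32.1 | 2.4 |
| ochre | 30.0 | 42.5 | 6.5 |
| ochre | 50.0 | 46.0 | 10.5 |
| amber | 1.50 | 37.0 | 10.8 |
| amber | 3.00 | 37.0 | 19.2 |
| amber | 5.00 | 34.4 | 26.5 |
| amber | 6.00 | 33.0 | 28.2 |

(standard deviation of a reading: 0.3 percentage points)

- the earlier runs were read with a standard deviation of 0.3 percentage points
- the share counts what is present at the end, not what went on to other products

- which flask leads in share of target in all that became target or isomer of the product ("all alike" within 1.5 percentage points) (Saturday's / Tuesday's / Friday's / Sunday's / all alike)
- share of target in all that became target or isomer of the product, Saturday's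
- share of target in all that became target or isomer of the product, Tuesday's
- share of target in all that became target or isomer of the product, Friday's
- share of target in all that became target or isomer of the product, Sunday's

- Take the main step by itself: substrate gives target, no Q appears, and the share stands at 100 %.
- Now add one process, target going on to Q. Let ρ be Q/P, and let the dose be loading times time. For small ρ, the working rule is that ρ grows in proportion to the dose at a fixed temperature.
- The ochre run supports this: from 15.0 min to 30.0 min, time went up twice and ρ went up twice.
- So each run can be scaled to the dose of the new flasks. Call the result ρ*, the isomer ratio at the asked dose. The ochre reading at 30.0 min gives ρ* = 0.0225 at 40 °C.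
- The amber reading at 3.00 min gives ρ* = 0.346 at 82 °C.
- An Arrhenius line through these two readings has a slope of 7240 K.
- On that line, ρ* is 0.0323 for Sunday's, 0.170 for Friday's, 0.710 for Saturday's and 2.48 for Tuesday's.
- The shares are then 96.9 %, 85.5 %, 58.5 % and 28.7 %, so Sunday's leads.
- Now add the rest. In the amber run, time rose 4.00-fold from the first reading to the last, but ρ rose 2.93-fold. So in the amber run ρ falls behind the nominal dose. This reckoning thus takes the Tuesday's figure as a low estimate and expects a higher share.
- The forecast names Sunday's, with 94 % for Sunday's, 82 % for Friday's, 63 % for Saturday's and 44 % for Tuesday's; its caution reads “The 120 °C value is uncertain”, and its Tuesday's figure lies above this reckoning's low estimate.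
- The flasks give Sunday's as the leader, with 96.9 % for Sunday's, 84.8 % for Friday's, 59.6 % for Saturday's and 42.9 % for Tuesday's.

    substrate + free catalyst ⇌ target + free catalyst, rate k1*[substrate]*[free catalyst] forward; the back reaction follows from the equilibrium constant (K = 1.20, k = 59.0 L mol⁻¹ s⁻¹, Ea = 54.0 kJ mol⁻¹, ΔH = −10.0 kJ mol⁻¹)
    target + free catalyst ⇌ isomer of the product + free catalyst, rate k2*[free catalyst]*[target] forward; the back reaction follows from the equilibrium constant (K = 12.0, k = 20.0 L mol⁻¹ s⁻¹, Ea = 62.0 kJ mol⁻¹, ΔH = 19.0 kJ mol⁻¹)
    free catalyst + target → spent catalyst A (k = 0.00390 L mol⁻¹ s⁻¹, Ea = 85.0 kJ mol⁻¹)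
    2 free catalyst → spent catalyst B (k = 17.0 L mol⁻¹ s⁻¹, Ea = 51.0 kJ mol⁻¹)
    (constants at 70 °C)

- Tuesday's ends at ρ = 1.33, lower than the 2.48 of the straight line. The neighbouring flask is Tuesday's with 0.085 mol% of free catalyst, so its dose is 1.70 times that of Tuesday's. That neighbouring flask holds 43.3 % isomer of the product against 22.0 % target, so its ρ is 1.97. This ρ is 1.48 times that of Tuesday's, a smaller rise than the rise in dose, and the share in that neighbouring flask is 33.6 %.

The earlier runs and the new flask come from a simulation with constants of no real substance.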